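**Retrosynthetic overview**

1. Skeleton numbering: C1 lavandulyl bridgehead, C2 ring C=O, C3 benzoyl carbon, C4 C–OMe, C5 prenyl bridgehead, C6 CMe2, C7 CH(prenyl), C8 CH2, C9 bridging C=O; ring A = C1, C8, C7, C6, C5, C9; ring B = C1 to C5 plus C9; exo/endo at C7 = away from/toward ring B.
2. Feature used: the quaternary C5 lies between the two oxygen-bearing carbons C4 and C9, so ring B can be taken back to an achiral 1-substituted 2,6-dimethoxycyclohexa-2,5-diene (Birch product) whose two enol ethers are mirror-image related.
3. Key disconnection C1–C8 (ring B first from the arene, ring A second): the diazoketone carbon C8, tethered through C6–C7, is added as a chiral copper carbenoid across one enol ether (C9=C1); acid then breaks the temporary C8–C9 bond and leaves the C9 ketone.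
4. After it: C7 ketone to exo allyl by radical allylation, with C9 parked as a silyl-protected alcohol because the bridging ketone cannot be enolised but does take hydride; then C2 allylic oxidation; then both allyl groups to prenyl by cross-metathesis (the C5 chain is carried as allyl so that no prenyl C–H competes in the oxidation).
5. Last disconnections: C1–lavandulyl (bridgehead carbanion plus (S)-lavandulyl triflate from resolved lavandulol) and C3–benzoyl (vinyl lithiation, benzoyl chloride).

Key step: step 7

Assumption: one antipode of the bisoxazoline is taken to direct the carbenoid to the enol ether that gives the drawn enantiomer; which one does so is to be established on the first run.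
Assumption: the lipase is taken to acylate (R)-lavandulol faster, so that the S alcohol is the one recovered unreacted.

**Route**

Step 1
Reactants: 1 2-(2,6-dimethoxyphenyl)acetonitrile
Product: 2 2-(2,6-dimethoxyphenyl)-2-methylpropanenitrile
Conditions: NaH (2.5 equiv), MeI (3 equiv), THF, 0 °C → rt
Reagents that add atoms: iodomethane, CI
Why: Double SN2 C-methylation of the benzylic nitrile anion, the second methylation staying fast because MeI is small and the nitrile-stabilised anion is unhindered.

Step 2
Reactants: 2 2-(2,6-dimethoxyphenyl)-2-methylpropanenitrile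
Product: 4 3-(2,6-dimethoxyphenyl)-3-methylbutan-2-one, via ketimine 3 (not isolated)
Conditions: MeLi (2 equiv), Et2O–toluene, 0 → 40 °C; then 2 M HCl, rt
Reagents that add atoms: methyllithium, [Li]C; water, O
Why: Organolithium addition to a nitrile stops at the N-lithio ketimine, which aqueous acid hydrolyses to the methyl ketone (nitrile-to-ketone synthesis), and the quaternary α-carbon offers no proton to lose.

Step 3
Reactants: 4 3-(2,6-dimethoxyphenyl)-3-methylbutan-2-one
Product: 6 3-(2,6-dimethoxycyclohexa-2,5-dien-1-yl)-3-methylbutan-2-ol (racemic), via aryl carbinol 5 (not isolated)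
Conditions: Li (8 equiv), NH3 (l), THF, t-BuOH, −78 → −33 °C; solid NH4Cl, no acid in the work-up
Reagents that add atoms: none
Why: Dissolving-metal reduction takes the ketone to its alkoxide and then, as a Birch reduction, the 2-alkyl-1,3-dimethoxybenzene to the 2,5-dihydro compound with both methoxy groups on double bonds; the carbinol centre is racemic and is oxidised again in step 5.

Step 4
Reactants: 6 3-(2,6-dimethoxycyclohexa-2,5-dien-1-yl)-3-methylbutan-2-ol; 7 allyl bromide
Product: 8 3-[2,6-dimethoxy-1-(prop-2-enyl)cyclohexa-2,5-dien-1-yl]-3-methylbutan-2-ol (racemic)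
Conditions: s-BuLi (2.3 equiv), TMEDA, THF, −78 → −40 °C; then 7 (1.1 equiv), −78 °C
Reagents that add atoms: none
Why: Alkoxide-directed lithiation removes the doubly allylic ring C–H between the two methoxy-bearing carbons, and the pentadienyl anion is alkylated at its central carbon, where the charge is highest, which creates the quaternary C5 (lithiation–alkylation of a 1,5-dimethoxycyclohexa-1,4-diene).

Step 5
Reactants: 8 3-[2,6-dimethoxy-1-(prop-2-enyl)cyclohexa-2,5-dien-1-yl]-3-methylbutan-2-ol
Product: 9 3-[2,6-dimethoxy-1-(prop-2-enyl)cyclohexa-2,5-dien-1-yl]-3-methylbutan-2-one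
Conditions: Dess–Martin periodinane, pyridine, CH2Cl2, 0 °C → rt
Reagents that add atoms: none
Why: Dess–Martin oxidation under pyridine buffer turns the hindered secondary alcohol into the methyl ketone without the acid that would hydrolyse the enol ethers.

Step 6
Reactants: 9 3-[2,6-dimethoxy-1-(prop-2-enyl)cyclohexa-2,5-dien-1-yl]-3-methylbutan-2-one
Product: 11 1-diazo-3-[2,6-dimethoxy-1-(prop-2-enyl)cyclohexa-2,5-dien-1-yl]-3-methylbutan-2-one, via trifluoroacetyl ketone 10 (not isolated)
Conditions: LiN(SiMe3)2, THF, −78 °C; CF3CO2CH2CF3; then CH3SO2N3, Et3N, H2O (1 equiv), MeCN, rt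
Reagents that add atoms: methanesulfonyl azide, CS(=O)(=O)N=[N+]=[N-] (gives the N2 of 11); 2,2,2-trifluoroethyl trifluoroacetate, O=C(OCC(F)(F)F)C(F)(F)F (gives the CF3CO group of 10 only)
Why: Regitz-type deacylative diazo transfer: the only enolisable position (the CH3) is trifluoroacetylated through its lithium enolate and the activated diketone takes the diazo group from the sulfonyl azide with loss of the trifluoroacetyl group, so neither a free acid nor an acid chloride meets the enol ethers.

Step 7
Reactants: 11 1-diazo-3-[2,6-dimethoxy-1-(prop-2-enyl)cyclohexa-2,5-dien-1-yl]-3-methylbutan-2-one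
Product: 13 5-allyl-4-methoxy-6,6-dimethylbicyclo[3.3.1]non-3-ene-7,9-dione, via methoxycyclopropane 12 (not isolated)
Conditions: [Cu(MeCN)4]PF6 (5 mol%, monovalent copper), 2,2'-(propane-2,2-diyl)bis(4-tert-butyl-4,5-dihydrooxazole) (6 mol%, the enantiomer that delivers the drawn configuration of 12), toluene, rt, slow addition of 11; then 0.1 M HCl, THF–H2O, 0 °C, short contact, NaHCO3
Reagents that add atoms: water, O
Why: The copper–bisoxazoline complex turns the diazoketone into an electrophilic carbenoid at C8, which adds across one of the two mirror-image-related methoxy enol ethers (C9=C1) to give 12; the closest known reaction type is the catalytic asymmetric intramolecular cyclopropanation of α-diazoketones onto methoxycyclohexadienes. This first closure forms the five-membered ring C5–C6–C7–C8–C9 by 5-exo delivery of the tethered carbenoid, together with the three-membered ring C1–C8–C9. In dilute acid the C7 carbonyl is protonated and the C8–C9 bond, which joins the methoxy donor carbon to the carbon α to the ketone, breaks heterolytically; water converts the C9 oxocarbenium ion into the ketone with loss of methanol, so the surviving C1–C8 bond amounts to a six-membered closure of ring A. C5 becomes stereogenic through the ligand's choice of enol ether, and C1 follows from it because the tether can deliver C8 only to the ring face on which it stands. The step needs group selectivity between the enol ethers (ligand), chemoselectivity for an enol ether over the allyl group (far more nucleophilic, and it leads to a five-membered ring), and opening without hydrolysis of the C4 enol ether (the push–pull cyclopropane ionises more easily than an enol ether next to a quaternary carbon and a β-carbonyl is protonated).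

Step 8
Reactants: 13 5-allyl-4-methoxy-6,6-dimethylbicyclo[3.3.1]non-3-ene-7,9-dione
Product: 14 5-allyl-9-hydroxy-4-methoxy-6,6-dimethylbicyclo[3.3.1]non-3-en-7-one (9-OH drawn on the ring A side)
Conditions: LiN(i-Pr)2 (1.1 equiv), THF, −78 °C; then LiAlH4, −78 → 0 °C; aq. KNaC4H4O6
Reagents that add atoms: none
Why: In situ enolate protection: only the C7 ketone can be enolised (toward C8), so the amide base masks it as the lithium enolate and LiAlH4 reduces the non-enolisable bridging C9 ketone alone; hydride is expected from the more open face over ring B, and the C9 configuration does not matter because C9 is reoxidised in step 14.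

Step 9
Reactants: 14 5-allyl-9-hydroxy-4-methoxy-6,6-dimethylbicyclo[3.3.1]non-3-en-7-one
Product: 15 5-allyl-4-methoxy-6,6-dimethyl-9-(triethylsilyloxy)bicyclo[3.3.1]non-3-en-7-one
Conditions: Et3SiOSO2CF3 (1.3 equiv), 2,6-lutidine, CH2Cl2, −78 °C
Reagents that add atoms: triethylsilyl trifluoromethanesulfonate, CC[Si](CC)(CC)OS(=O)(=O)C(F)(F)F
Why: Silyl triflate silylation reaches the hindered secondary alcohol at low temperature, while the lutidine buffer keeps the enol ether and the ketone untouched.

Step 10
Reactants: 15 5-allyl-4-methoxy-6,6-dimethyl-9-(triethylsilyloxy)bicyclo[3.3.1]non-3-en-7-one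
Product: 16 5-allyl-4-methoxy-6,6-dimethyl-9-(triethylsilyloxy)bicyclo[3.3.1]non-3-en-7-ol (7-OH endo)
Conditions: LiAlH4, THF, 0 °C
Reagents that add atoms: none
Why: Hydride reduction of the only carbonyl left; attack from the exo face (the endo face is covered by ring B) should give the endo alcohol, and either epimer would serve because C7 becomes a radical in step 12.

Step 11
Reactants: 16 5-allyl-4-methoxy-6,6-dimethyl-9-(triethylsilyloxy)bicyclo[3.3.1]non-3-en-7-ol
Product: 17 O-[5-allyl-4-methoxy-6,6-dimethyl-9-(triethylsilyloxy)bicyclo[3.3.1]non-3-en-7-yl] S-methyl dithiocarbonate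
Conditions: NaH, THF, 0 °C → rt; CS2; MeI
Reagents that add atoms: carbon disulfide, S=C=S; iodomethane, CI
Why: Xanthate formation (alkoxide addition to CS2, then S-methylation) works on hindered alkoxides because CS2 is small, and it provides the radical precursor.

Step 12
Reactants: 17 O-[5-allyl-4-methoxy-6,6-dimethyl-9-(triethylsilyloxy)bicyclo[3.3.1]non-3-en-7-yl] S-methyl dithiocarbonate
Product: 18 5,7-diallyl-4-methoxy-6,6-dimethyl-9-(triethylsilyloxy)bicyclo[3.3.1]non-3-ene (7-allyl exo)
Conditions: Bu3SnCH2CH=CH2 (5 equiv), AIBN (portions), benzene, 80 °C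
Reagents that add atoms: allyltributylstannane, C=CC[Sn](CCCC)(CCCC)CCCC
Why: Keck radical allylation: the stannyl radical adds to the thiocarbonyl, the C7 radical is released and is captured by the allylstannane on its exo face because the endo face is shielded by ring B, which sets C7 (allyl exo, H endo); the C5 allyl group is equatorial on ring A and cannot be reached by the radical.

Step 13
Reactants: 18 5,7-diallyl-4-methoxy-6,6-dimethyl-9-(triethylsilyloxy)bicyclo[3.3.1]non-3-ene
Product: 19 5,7-diallyl-4-methoxy-6,6-dimethylbicyclo[3.3.1]non-3-en-9-ol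
Conditions: Bu4NF, THF, rt → 40 °C
Reagents that add atoms: none
Why: Fluoride cleavage of the silyl ether under non-acidic conditions, which the methyl enol ether tolerates.

Step 14
Reactants: 19 5,7-diallyl-4-methoxy-6,6-dimethylbicyclo[3.3.1]non-3-en-9-ol
Product: 20 5,7-diallyl-4-methoxy-6,6-dimethylbicyclo[3.3.1]non-3-en-9-one
Conditions: Dess–Martin periodinane, NaHCO3, CH2Cl2, rt
Reagents that add atoms: none
Why: Buffered Dess–Martin oxidation returns the bridging C9 ketone and removes the temporary C9 stereocentre.

Step 15
Reactants: 20 5,7-diallyl-4-methoxy-6,6-dimethylbicyclo[3.3.1]non-3-en-9-one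
Product: 21 5,7-diallyl-4-methoxy-6,6-dimethylbicyclo[3.3.1]non-3-ene-2,9-dione
Conditions: Rh2(cap)4 (1 mol%; dirhodium tetrakis(caprolactamate), Rh2(C6H10NO)4), t-BuOOH (5 equiv), K2CO3, CH2Cl2, rt
Reagents that add atoms: tert-butyl hydroperoxide, CC(C)(C)OO
Why: Allylic C–H oxidation by tert-butylperoxyl radicals: the C2–H bonds are the weakest in the molecule because the derived allyl radical is stabilised by the C4 methoxy group, and the peroxide formed at the less hindered C2 collapses to the ketone of the vinylogous ester, while the terminal allyl groups have stronger allylic C–H bonds.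

Step 16
Reactants: 21 5,7-diallyl-4-methoxy-6,6-dimethylbicyclo[3.3.1]non-3-ene-2,9-dione
Product: 22 4-methoxy-6,6-dimethyl-5,7-bis(3-methylbut-2-enyl)bicyclo[3.3.1]non-3-ene-2,9-dione (7-prenyl exo)
Conditions: 2-methylbut-2-ene (large excess), second-generation Grubbs catalyst RuCl2(=CHPh)(PCy3)(H2IMes) (5 mol%), CH2Cl2, 40 °C
Reagents that add atoms: 2-methylbut-2-ene, CC=C(C)C
Why: Olefin cross-metathesis converts both terminal allyl groups into prenyl groups with loss of propene, and the trisubstituted, electron-poor ring alkene does not engage the ruthenium carbene.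

Step 17
Reactants: 23 (±)-lavandulol
Product: 24 (S)-lavandulol
Conditions: Candida antarctica lipase B (immobilised), vinyl acetate, hexane, 30 °C, taken past half conversion; chromatography
Reagents that add atoms: none
Why: Lipase-catalysed kinetic resolution by transesterification: the enzyme is expected to acylate the R alcohol faster, so the alcohol recovered after more than half conversion should be the S enantiomer, whose purity would be checked before use.

Step 18
Reactants: 24 (S)-lavandulol
Product: 25 (S)-lavandulyl trifluoromethanesulfonate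
Conditions: (CF3SO2)2O, 2,6-lutidine, CH2Cl2, −78 °C; cold filtration, used at once
Reagents that add atoms: trifluoromethanesulfonic anhydride, O=S(=O)(OS(=O)(=O)C(F)(F)F)C(F)(F)F
Why: O-triflation of a primary alcohol at low temperature does not touch the stereocentre and gives the most reactive alkylating form of the β-branched chain.

Step 19
Reactants: 22 4-methoxy-6,6-dimethyl-5,7-bis(3-methylbut-2-enyl)bicyclo[3.3.1]non-3-ene-2,9-dione; 25 (S)-lavandulyl trifluoromethanesulfonate
Product: 26 4-methoxy-6,6-dimethyl-5,7-bis(3-methylbut-2-enyl)-1-[(2R)-5-methyl-2-(prop-1-en-2-yl)hex-4-enyl]bicyclo[3.3.1]non-3-ene-2,9-dione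
Conditions: LiN(i-Pr)2 (1.3 equiv), THF, −78 °C; then 25 (2.5 equiv), −78 → −30 °C
Reagents that add atoms: none
Why: Bridgehead lithiation–alkylation: the C1–H between the C9 ketone and the C2 carbonyl is removed by the amide base (as is done with allylic halides on O-methylated bicyclo[3.3.1]nonane-2,4,9-triones) and the carbanion displaces triflate from the primary carbon by SN2; C1 keeps its configuration because a bridgehead cannot invert, and the side-chain stereocentre is not involved.

Step 20
Reactants: 26 4-methoxy-6,6-dimethyl-5,7-bis(3-methylbut-2-enyl)-1-[(2R)-5-methyl-2-(prop-1-en-2-yl)hex-4-enyl]bicyclo[3.3.1]non-3-ene-2,9-dione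
Product: 27 CNP0385193.1 (3-benzoyl derivative of 26)
Conditions: lithium 2,2,6,6-tetramethylpiperidide (2 equiv), THF, −78 °C; PhCOCl, −78 → −40 °C
Reagents that add atoms: benzoyl chloride, O=C(Cl)c1ccccc1
Why: Vinyl C–H lithiation at C3, between the C2 carbonyl and the C4 methoxy group, by the hindered amide, followed by C-acylation with benzoyl chloride, completes the vinylogous ester of the target without touching any stereocentre.

**Compound list**

1 | 2-(2,6-dimethoxyphenyl)acetonitrile | N#CCc1c(OC)cccc1OC | starting material
2 | 2-(2,6-dimethoxyphenyl)-2-methylpropanenitrile | N#CC(C)(C)c1c(OC)cccc1OC | intermediate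
3 | 3-(2,6-dimethoxyphenyl)-3-methylbutan-2-imine | CC(=N)C(C)(C)c1c(OC)cccc1OC | intermediate (not isolated)
4 | 3-(2,6-dimethoxyphenyl)-3-methylbutan-2-one | CC(=O)C(C)(C)c1c(OC)cccc1OC | intermediate
5 | 3-(2,6-dimethoxyphenyl)-3-methylbutan-2-ol, racemic | CC(O)C(C)(C)c1c(OC)cccc1OC | intermediate (not isolated)
6 | 3-(2,6-dimethoxycyclohexa-2,5-dien-1-yl)-3-methylbutan-2-ol, racemic | COC1=CCC=C(OC)C1C(C)(C)C(C)O | intermediate
7 | allyl bromide | C=CCBr | starting material
8 | 3-[2,6-dimethoxy-1-(prop-2-enyl)cyclohexa-2,5-dien-1-yl]-3-methylbutan-2-ol, racemic | COC1=CCC=C(OC)C1(CC=C)C(C)(C)C(C)O | intermediate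
9 | 3-[2,6-dimethoxy-1-(prop-2-enyl)cyclohexa-2,5-dien-1-yl]-3-methylbutan-2-one | COC1=CCC=C(OC)C1(CC=C)C(C)(C)C(C)=O | intermediate
10 | 1,1,1-trifluoro-5-[2,6-dimethoxy-1-(prop-2-enyl)cyclohexa-2,5-dien-1-yl]-5-methylhexane-2,4-dione | COC1=CCC=C(OC)C1(CC=C)C(C)(C)C(=O)CC(=O)C(F)(F)F | intermediate (not isolated)
11 | 1-diazo-3-[2,6-dimethoxy-1-(prop-2-enyl)cyclohexa-2,5-dien-1-yl]-3-methylbutan-2-one (achiral key-step precursor) | COC1=CCC=C(OC)C1(CC=C)C(C)(C)C(=O)C=[N+]=[N-] | intermediate
12 | tricyclic methoxycyclopropyl ketone: C8 bonded to both C1 and C9, C7 ketone, 4,9-dimethoxy, 5-allyl, 6,6-dimethyl | COC1=CC[C@@H]2[C@@H]3C(=O)C(C)(C)[C@@]1(CC=C)[C@]23OC | intermediate (not isolated)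
13 | 5-allyl-4-methoxy-6,6-dimethylbicyclo[3.3.1]non-3-ene-7,9-dione, C1 and C5 as in the target (key-step product) | [C@@H]12CC(=O)C(C)(C)[C@@](CC=C)(C1=O)C(OC)=CC2 | intermediate
14 | 5-allyl-9-hydroxy-4-methoxy-6,6-dimethylbicyclo[3.3.1]non-3-en-7-one, 9-OH on the ring A side (expected epimer) | [C@@H]12CC(=O)C(C)(C)[C@@](CC=C)([C@H]1O)C(OC)=CC2 | intermediate
15 | 9-O-triethylsilyl ether of 14 | [C@@H]12CC(=O)C(C)(C)[C@@](CC=C)([C@H]1O[Si](CC)(CC)CC)C(OC)=CC2 | intermediate
16 | 5-allyl-4-methoxy-6,6-dimethyl-9-(triethylsilyloxy)bicyclo[3.3.1]non-3-en-7-ol, 7-OH endo | [C@@H]12C[C@H](O)C(C)(C)[C@@](CC=C)([C@H]1O[Si](CC)(CC)CC)C(OC)=CC2 | intermediate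
17 | S-methyl dithiocarbonate (xanthate) of 16 | [C@@H]12C[C@H](OC(=S)SC)C(C)(C)[C@@](CC=C)([C@H]1O[Si](CC)(CC)CC)C(OC)=CC2 | intermediate
18 | 5,7-diallyl-4-methoxy-6,6-dimethyl-9-(triethylsilyloxy)bicyclo[3.3.1]non-3-ene, 7-allyl exo | [C@@H]12C[C@@H](CC=C)C(C)(C)[C@@](CC=C)([C@H]1O[Si](CC)(CC)CC)C(OC)=CC2 | intermediate
19 | 5,7-diallyl-4-methoxy-6,6-dimethylbicyclo[3.3.1]non-3-en-9-ol | [C@@H]12C[C@@H](CC=C)C(C)(C)[C@@](CC=C)([C@H]1O)C(OC)=CC2 | intermediate
20 | 5,7-diallyl-4-methoxy-6,6-dimethylbicyclo[3.3.1]non-3-en-9-one | [C@@H]12C[C@@H](CC=C)C(C)(C)[C@@](CC=C)(C1=O)C(OC)=CC2 | intermediate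
21 | 5,7-diallyl-4-methoxy-6,6-dimethylbicyclo[3.3.1]non-3-ene-2,9-dione | [C@@H]12C[C@@H](CC=C)C(C)(C)[C@@](CC=C)(C1=O)C(OC)=CC2=O | intermediate
22 | 4-methoxy-6,6-dimethyl-5,7-bis(3-methylbut-2-enyl)bicyclo[3.3.1]non-3-ene-2,9-dione, 7-prenyl exo | [C@@H]12C[C@@H](CC=C(C)C)C(C)(C)[C@@](CC=C(C)C)(C1=O)C(OC)=CC2=O | intermediate
23 | (±)-lavandulol | CC(C)=CCC(CO)C(C)=C | starting material
24 | (S)-lavandulol | C=C(C)[C@H](CC=C(C)C)CO | intermediate
25 | (S)-lavandulyl trifluoromethanesulfonate | C=C(C)[C@H](CC=C(C)C)COS(=O)(=O)C(F)(F)F | intermediate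
26 | 1-lavandulyl derivative of 22, side chain (2R) | C=C(C)[C@H](CC=C(C)C)C[C@@]12C[C@@H](CC=C(C)C)C(C)(C)[C@@](CC=C(C)C)(C1=O)C(OC)=CC2=O | intermediate
27 | CNP0385193.1 | C=C(C)[C@H](CC=C(C)C)C[C@@]12C[C@@H](CC=C(C)C)C(C)(C)[C@@](CC=C(C)C)(C1=O)C(OC)=C(C(=O)c1ccccc1)C2=O | target

**Step count**

Total steps: 20. Longest linear sequence: 18 (steps 1 to 16, then 19 and 20); steps 17 and 18 make the side-chain fragment.

**Steps most likely to fail**

Step 19. The strongly basic bridgehead carbanion may remove the allylic β-hydrogen of the branched homoallylic triflate (elimination), or the triflate may ionise, faster than the slow substitution at a β-branched carbon. Fallback, from 22 (with 24 as side-chain source) back to 26: 24 is oxidised with buffered Dess–Martin periodinane at 0 °C to (S)-lavandulal F1, which is used cold and at once. The bridgehead lithium species from 22 (LiN(i-Pr)2, THF, −78 °C) adds to the aldehyde carbonyl, which has no elimination channel and no β-branching penalty, to give the carbinol F2 as either epimer. PhOC(S)Cl, pyridine and DMAP convert it to the phenyl thionocarbonate F3. Barton–McCombie deoxygenation with Bu3SnH at high concentration (AIBN, toluene, 80 °C; the high concentration suppresses vinyl or acyl shifts of the intermediate radical) gives 26.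

Step 7. The chiral catalyst may discriminate poorly between the two enol ethers, so that the bicycle is formed with low enantiomeric purity. Fallback, from 11 back to 13: 11 is decomposed with achiral Cu(acac)2 (copper bis(acetylacetonate), divalent copper) in toluene at 80 °C and opened with dilute acid as in step 7. This gives 12 together with ent-12 F4, and then 13 together with ent-13 F5. The racemate is resolved by preparative chromatography on a chiral stationary phase, and 13 re-enters at step 8; resolution replaces asymmetric catalysis.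

Step 12. The hindered C7 radical may add too slowly to the allylstannane, so that hydrogen abstraction or transannular addition to the C3=C4 enol ether takes over. Fallback, from 17 back to 19: the allyl group is built in two stages with a faster radical trap. Giese addition of the C7 radical (Bu3SnH by syringe pump, AIBN, benzene, 80 °C) to phenyl vinyl sulfone gives the exo 2-(phenylsulfonyl)ethyl compound F6. Deprotonation α to sulfur (n-BuLi, THF, −78 °C) and alkylation with Me3SiCH2I give the β-silyl sulfone F7. Bu4NF in warm THF then eliminates sulfinate and silicon to the terminal alkene and removes the silyl ether in the same operation, giving 19.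

Further compounds
F1 | step 19 | (S)-lavandulal, (2S)-5-methyl-2-(prop-1-en-2-yl)hex-4-enal | C=C(C)[C@H](CC=C(C)C)C=O
F2 | step 19 | bridgehead carbinol from 22 and F1 (carbinol centre either epimer) | C=C(C)[C@H](CC=C(C)C)C(O)[C@@]12C[C@@H](CC=C(C)C)C(C)(C)[C@@](CC=C(C)C)(C1=O)C(OC)=CC2=O
F3 | step 19 | O-phenyl thionocarbonate of F2 | C=C(C)[C@H](CC=C(C)C)C(OC(=S)Oc3ccccc3)[C@@]12C[C@@H](CC=C(C)C)C(C)(C)[C@@](CC=C(C)C)(C1=O)C(OC)=CC2=O
F4 | step 7 | ent-12, mirror image of the methoxycyclopropane | COC1=CC[C@H]2[C@H]3C(=O)C(C)(C)[C@]1(CC=C)[C@@]23OC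
F5 | step 7 | ent-13, mirror image of the bicyclic dione | [C@H]12CC(=O)C(C)(C)[C@](CC=C)(C1=O)C(OC)=CC2
F6 | step 12 | 5-allyl-4-methoxy-6,6-dimethyl-7-exo-[2-(phenylsulfonyl)ethyl]-9-(triethylsilyloxy)bicyclo[3.3.1]non-3-ene | [C@@H]12C[C@@H](CCS(=O)(=O)c3ccccc3)C(C)(C)[C@@](CC=C)([C@H]1O[Si](CC)(CC)CC)C(OC)=CC2
F7 | step 12 | α-(trimethylsilylmethyl) derivative of sulfone F6 (sulfone carbon either epimer) | [C@@H]12C[C@@H](CC(C[Si](C)(C)C)S(=O)(=O)c3ccccc3)C(C)(C)[C@@](CC=C)([C@H]1O[Si](CC)(CC)CC)C(OC)=CC2
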